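How far does the electrophile get in 40 h as you raise the nucleophile?

common to all: electrophile 0.39 M

|  | nucleophile | protic impurity | remark | time |
|---|---|---|---|---|
| ash | 0.36 M | 7.8 mM | run made earlier |  |
| oak | 0.73 M | 7.8 mM | run made earlier |  |
| cedar | 1.5 M | 7.8 mM | run made earlier |  |
| Sunday's | 0.350 M | 7.80 mM |  | 40 h |
| Wednesday's | 0.700 M | 7.80 mM |  | 40 h |
| Friday's | 1.40 M | 7.80 mM |  | 40 h |

| run | time / h | electrophile / % | target / % |
|---|---|---|---|
| ash | 2.00 | 74.9 | 23.0 |
| ash | 5.00 | 65.0 | 32.5 |
| ash | 10.0 | 60.7 | 36.7 |
| ash | 15.0 | 59.7 | 38.2 |
| ash | 20.0 | 58.9 | 39.6 |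
| oak | 1.50 | 64.3 | 33.5 |
| oak | 3.00 | 52.6 | 45.5 |
| oak | 6.00 | 42.8 | 55.9 |
| oak | 10.0 | 37.7 | 60.8 |
| oak | 20.0 | 34.2 | 63.6 |
| cedar | 4.00 | 27.1 | 71.0 |
| cedar | 8.00 | 18.0 | 79.7 |
| cedar | 12.0 | 14.8 | 83.6 |
| cedar | 15.0 | 13.5 | 84.9 |
| cedar | 20.0 | 11.4 | 86.7 |

(scatter of a reading: 0.3 percentage points)

- part of the electrophile that has reacted at the end, Sunday's
- part of the electrophile that has reacted at the end, Wednesday's
- part of the electrophile that has reacted at the end, Friday's
- what raising the concentration of nucleophile from its lowest to its highest value here does to the part of the electrophile that has reacted (changes below 5 percentage points count as none) (it rises / no change / it falls)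



Climb the ladder of the ash run, fastest rung first. By the first reading of the ash run a gap of 2.10% has opened in the balance, and the protic impurity was charged at 2.00% of the electrophile. So I book that share as lost early to the impurity. The next rung takes hours: in the ash run the electrophile is down to 60.7% at 10.0 h. The last rung is a crawl. From 15.0 h to 20.0 h the ash run gains 1.4 percentage points of target, with 58.9% of the electrophile still standing.

So measure each stop by a price: equivalents of nucleophile charged, divided by the fraction of the electrophile that is target at the last reading. One nucleophile per target is the zero of this scale. The ash run reads 2.33, the oak run 2.94 and the cedar run 4.44. Between ash and oak the price climbs 0.645 per equivalent. Run that line back and you get the floor, the price read back to a vanishing charge: 1.74. That is above one.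

My reckoning: the equivalents over the price on that line, plus the impurity share. It gives 40.8% for Sunday's, 64.0% for Wednesday's and 90.6% for Friday's. These are stops at the age of the last readings, and any creep comes on top.

The forecast finds that the falling rate “suggests the reaction is dying” and gives 42% (40% to 45%), 67% (64.5% to 70%) and 88% (85.5% to 91%), and says it rises. My Wednesday's lies below it and my Friday's above it.

The flasks give 41.4%, 66.2% and 89.7%: it rises, by 48 points.

    electrophile + nucleophile → acid set free + target (k = 0.590 L mol⁻¹ h⁻¹)
    nucleophile + acid set free ⇌ protonated nucleophile, settled at all times (K = 6600 L mol⁻¹)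
    2 nucleophile → self-condensation product (k = 0.230 L mol⁻¹ h⁻¹)
    electrophile + protic impurity → quenched substrate (k = 6.90 L mol⁻¹ h⁻¹)
    nucleophile + acid set free ⇌ idle adduct, settled at all times (K = 1.20 L mol⁻¹)

At 1.63 h in Sunday's flask, the main step uses nucleophile 2.6 times as fast as self-condensation does. At 40.0 h Sunday's flask has 0.37% of its nucleophile free, the limiting reagent, against 59% of its electrophile, and 39.3% of the nucleophile charge stands as protonated nucleophile. Sunday's price there is 2.28. Take the neighbour of Sunday's with 1.6 M of electrophile, charged at 0.219 equivalents. The floor and slope give it a price of 1.88, so 11.7% target. At 40.0 h that neighbour holds 12.1%.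

All runs stem from a simulated flask for an exercise; noise was put on by code.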